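# Proposed synthesis of (2S)-5,7-dihydroxy-2-(4-hydroxy-3-methoxyphenyl)-8-prenylchroman-4-one (17)

## The problem

Target 17 is a (2S)-flavanone in which ring A, a phloroglucinol ring, is fused through O1 and C4a to the dihydropyranone ring C, and C2 of ring C carries ring B, a 4-hydroxy-3-methoxyphenyl group. Ring A is pentasubstituted: the prenyl group must stand at C8, between O1 and the 7-hydroxyl, and not at C6, so one of three equivalent phloroglucinol oxygens has to be singled out as O1 and both the acyl carbon C4 and the prenyl group have to be placed next to it. C2 is the only stereocentre, nothing in the molecule can direct it, and so it must come from a reagent or catalyst. It is also fragile: the C2–O1 bond is beta to the ketone, and base or hot acid opens ring C to the achiral 2'-hydroxychalcone and recloses it without memory of configuration, so the centre is best set late and followed only by mild, non-basic chemistry. The prenyl alkene next to a phenol tolerates neither strong acid nor electrophiles (closure to a chroman or an iodo ether) nor hydrogenation, and the three phenols need protection that comes off without base. The feature that opens the molecule is that ring C is ring A joined through O1 and C4a to one carbonyl carbon, C4, and a two-carbon unit, C3–C2, bearing ring B: at the flavone oxidation level these pieces are an ortho-iodophenol, carbon monoxide and an arylacetylene. The flavone so formed is flat and stable, and its C2=C3 bond is the handle for a catalyst-controlled hydride addition that creates C2.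

## Retrosynthesis

**Target 17 to protected flavanone 16.** Only the three methoxymethyl (MOM) groups on O5, O7 and O4' are removed. Acetals are preferred to the neighbouring choices because these oxygens must pass through a hot secondary amine, a thermal rearrangement and a hydridic copper catalyst, and must then be freed without base. Silyl ethers would be at risk in the hot amine, benzyl ethers cannot be hydrogenolysed beside the prenyl alkene, and esters would need base next to a base-labile stereocentre. Compound 16 is no simpler in skeleton, but it is the form in which C2 can be made and handled. The forward step must cleave three acetals faster than acid attacks the prenyl alkene or opens ring C.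

**Flavanone 16 to flavone 14.** The C2–H bond (with C3–H) is cut, which removes the only stereocentre. The neighbouring ways of making C2 are weaker here: oxa-Michael closure of a chalcone runs through the very equilibrium that racemises flavanones, and aryl transfer to a 2-unsubstituted chromone would need ring B as an organometallic and a separate chromone synthesis. Flavone 14 is achiral and robust, so all carbon–carbon chemistry can be finished before C2 exists. The forward reaction needs a chiral copper hydride to add to the Re face of C2, 1,4 and not 1,2, and to leave the isolated alkene alone.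

**Flavone 14 to iodophenol 7, alkyne 10 and carbon monoxide 11.** Three bonds are cut at once: C4a–C4, C4–C3 and O1–C2. The classical neighbours (acylation of ring A to a 2-hydroxyacetophenone, then chalcone formation and oxidative closure, or a diketone route) build the same ring over three or four steps, need an oxidation, and face the same question of which oxygen becomes O1. The three-component cut answers that question in the structure of 7: its only free hydroxyl lies between the iodide and the prenyl group. It also divides 14 into two aromatic halves of similar size and a one-carbon gas. The forward reaction needs carbonylation to come before alkynyl transfer, and six-membered closure to win over five-membered closure.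

**Iodophenol 7 to allyl iodophenol 6.** The C=C bond of the prenyl group is cut, so the side chain is carried as an allyl group and its terminal methylene is exchanged for an isopropylidene by cross-metathesis. Direct C-prenylation of a phloroglucinol phenoxide (from 1 or a partly protected form) gives O- and C-alkylated, mono- and bis-prenylated mixtures. A prenyl group also cannot be present when the iodine is introduced, because an iodonium source would close an iodo ether with the neighbouring hydroxyl. The forward step needs a metathesis catalyst that tolerates a free phenol and an aryl iodide.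

**Allyl iodophenol 6 to allylphenol 5.** The carbon–iodine bond at the future C4a is cut. Iodination is placed after the thermal rearrangement, so that no aryl iodide is heated, and before the prenyl group exists. The forward reaction needs substitution ortho to the free hydroxyl and not at the other free ring position, which lies between the two MOM ethers, and attack on the ring and not on the allyl alkene.

**Allylphenol 5 to allyl ether 3 (through dienone 4).** The ring–allyl bond is traced back to an O-allyl ether by a retro-Claisen step. This is the cut that solves the ring A problem. The rearrangement moves the allyl group from an oxygen to the carbon beside it and frees that oxygen, so one event both marks the future O1 and puts the side chain at the future C8. Because 3 is symmetrical, only one product can form.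

**Allyl ether 3 to phenol 2 and phloroglucinol 1.** The O-allyl bond and two MOM groups are removed. The twofold protection of 1 is statistical, and it is placed at the very start, on the cheapest material, where separation costs least.

**Alkyne 10 to aldehyde 9 and vanillin 8.** The triple bond is cut back to the aldehyde by a one-carbon homologation, and the MOM group is removed. Both steps are routine and give the ring B fragment in two steps from 8.

## Roads not taken

**Alternative 1:** The cut runs through ring A instead of ring C: C8–C8a and C4a–C5 are disconnected, leaving a chiral dihydropyranone that already holds C2 and ring B.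

- **Forward key step:** The bis(silyloxy)diene A1 (1-methoxy-7-methyl-1,3-bis(trimethylsilyloxy)octa-1,3,6-triene) would add across the C5=C6 bond of the sulfinyl dihydropyranone A2 ((2S)-2-[3-methoxy-4-(methoxymethoxy)phenyl]-5-(phenylsulfinyl)-2,3-dihydro-4H-pyran-4-one). Its prenyl-bearing terminus bonds to C6 (the later C8a) and its ketene-acetal carbon to C5 (the later C4a). Loss of the sulfenic acid and of the acetal methoxy group as its silyl ether would aromatise the new ring to A3, the 4'-MOM ether of the target.
- **Merits:** The diene places the prenyl group and both ring A hydroxyls, so the position of the side chain is never in doubt. This is a real advantage over the chosen plan, where it rests on a rearrangement and one regioselective iodination. C2 would come from a well-developed catalytic hetero-Diels–Alder reaction, and only one protecting group is left to remove.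
- **Weak points:** The C5=C6 bond of a dihydropyranone is part of a vinylogous ester and accepts dienes only after extra activation, so the sulfinyl group must be installed and oxidised (two steps, sulfur epimers). A1 must react at a substituted terminus, which slows the cycloaddition and makes it depend on diene geometry. The sulfenic acid elimination and aromatisation are run hot on a compound whose C2–O1 bond is beta to the ketone, with the free 5-hydroxyl of A3 present, which is the setting for loss of configuration by ring opening.
- **Comparison:** In step count the two roads are about level. Against the better regiocontrol of this road the chosen plan sets a ring-forming step with close analogy on ortho-iodophenols and a stereocentre made last, from an achiral flavone, that never sees heat or base.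

**Alternative 2:** The C2–C3 bond is cut.

- **Forward key step:** The diazoketone A4 (2-diazo-1-[4,6-bis(tert-butyldimethylsilyloxy)-2-{[4-(tert-butyldimethylsilyloxy)-3-methoxyphenyl]methoxy}-3-(3-methylbut-2-en-1-yl)phenyl]ethan-1-one) would be decomposed by Rh2(PTTL)4, dirhodium tetrakis(N-phthaloyl-tert-leucinate), as whichever enantiomer leads to the (2S)-flavanone. The carbene inserts into a benzylic C–H bond of the aryl benzyl ether, closing ring C and giving the tris-silyl flavanone A5 with C2 set by the catalyst.
- **Merits:** Ring and stereocentre arise in one catalytic step at the correct oxidation level, and a single desilylation would finish the synthesis. After its key step this road is one step shorter than the chosen one and needs no separate asymmetric reduction.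
- **Weak points:** The ether oxygen sits five atoms from the carbene carbon, so oxonium ylide formation and a [1,2]-benzyl shift to the five-membered benzofuranone skeleton is the expected main course. The wanted insertion closes a six-membered ring, whereas dirhodium carbenes prefer five. An acceptor-only ketocarbene is the least discriminating carbene class and has the electron-rich ring B within reach for aromatic cycloaddition. A4 is a pentasubstituted aryl ketone whose benzyl group must sit on the oxygen next to the prenyl group, which is the same differentiation problem as in 7, and it adds a hindered acid-to-diazoketone conversion.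
- **Comparison:** The chosen plan is longer after the key step but closes ring C by a reaction known on its substrate class, and it separates ring formation from stereocontrol so that each can be optimised alone.

**Alternative 3:** The C3–C4 and O1–C2 bonds are cut.

- **Forward key step:** A chiral phosphoric acid and an orthoformate would turn the salicylaldehyde A6 (2-hydroxy-4,6-bis(methoxymethoxy)-3-(3-methylbut-2-en-1-yl)benzaldehyde) into a methoxy-substituted ortho-quinone methide. This adds the styrene A7 (4-ethenyl-2-methoxy-1-(methoxymethoxy)benzene) to give the 2,4-cis-4-methoxyflavan A8.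
- **Merits:** Two fragments of the same size as those of the chosen plan are joined with C2 set in the ring-forming step itself, without metal, gas pressure or heat. A7 is one olefination from aldehyde 9. In convergence and mildness this road is at least the equal of the chosen one.
- **Weak points:** C4 arrives as a methyl ether at the alcohol oxidation level, so the acetal must be hydrolysed and the benzylic alcohol oxidised before deprotection. That is three steps after the stereocentre instead of one, with an oxidant that must spare the prenyl group and the electron-rich rings. The quinone methide from A6 carries three donor oxygens, so it is a weak electrophile and gives a loosely bound cation for the chiral anion. A7 is a 4-alkoxystyrene prone to acid-induced oligomerisation. MOM acetals can exchange under Brønsted acid and orthoester, and A6 needs the same differentiated oxygen pattern as 7.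
- **Comparison:** The chosen plan pays with an autoclave step and a separate reduction, and gains the correct oxidation level at C4 from the start and conditions (amine, CO) under which acetals and alkene are inert.

Key step: step 8

Remark on the chemistry: flavonoid numbering (O1, C2–C4, C4a, C5–C8, C8a; ring B 1'–6') is used throughout. The (S)-antipode of the bisphosphine in step 9 is written by analogy; the sense of induction must be confirmed, and the (R)-ligand is used instead if it is the one that delivers hydride to the Re face of C2.

## Route

Step 1
Reactants: 1 phloroglucinol (benzene-1,3,5-triol)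
Product: 2 3,5-bis(methoxymethoxy)phenol
Conditions: MOMCl (2 equiv), i-Pr2NEt, THF–CH2Cl2, 0 °C → rt; chromatography
Reagents that add atoms: chloromethyl methyl ether (MOMCl), COCCl
Why: O-Alkylation of a phenol with an alpha-chloro ether (MOM protection); the three hydroxyls are equivalent, so two equivalents of reagent should give the bis-ether as the main, separable component, and the mono- and tris-ethers can be returned to the process.

Step 2
Reactants: 2 3,5-bis(methoxymethoxy)phenol
Product: 3 1-(allyloxy)-3,5-bis(methoxymethoxy)benzene
Conditions: allyl bromide, K2CO3, acetone, reflux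
Reagents that add atoms: allyl bromide, C=CCBr
Why: Williamson ether synthesis on the single free phenol by SN2 displacement at a primary allylic bromide; the MOM acetals are inert to carbonate base.

Step 3
Reactants: 3 1-(allyloxy)-3,5-bis(methoxymethoxy)benzene
Product: 5 2-allyl-3,5-bis(methoxymethoxy)phenol, via ortho-dienone 4 (not isolated)
Conditions: PhNEt2, 190 °C
Reagents that add atoms: none
Why: Aromatic Claisen rearrangement: a concerted [3,3]-shift gives dienone 4, which tautomerises to phenol 5; the two ortho positions of 3 are equivalent, so only one product can form, and the basic solvent protects the acetals. The step places the side chain on the carbon next to the oxygen it sets free (the future C8 and O1).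

Step 4
Reactants: 5 2-allyl-3,5-bis(methoxymethoxy)phenol
Product: 6 2-allyl-6-iodo-3,5-bis(methoxymethoxy)phenol
Conditions: BnMe3N+ ICl2− (1.0 equiv), NaHCO3, CH2Cl2–MeOH, 0 °C
Reagents that add atoms: benzyltrimethylammonium dichloroiodate, C[N+](C)(C)Cc1ccccc1.Cl[I-]Cl
Why: Electrophilic aromatic iodination of a phenol with a buffered dichloroiodate; the ring, activated by three oxygens, should react far faster than the monosubstituted allyl alkene. Of its two free positions, C6 (ortho to the hydroxyl, the future C4a) is expected to be preferred over C4, which is wedged between two MOM ethers, in line with the known ortho-iodination of 3,5-dialkoxyphenols by this reagent.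

Step 5
Reactants: 6 2-allyl-6-iodo-3,5-bis(methoxymethoxy)phenol
Product: 7 2-iodo-3,5-bis(methoxymethoxy)-6-(3-methylbut-2-en-1-yl)phenol
Conditions: second-generation Grubbs catalyst RuCl2(=CHPh)(H2IMes)(PCy3) (3 mol %), 2-methyl-2-butene–CH2Cl2, rt → 40 °C
Reagents that add atoms: 2-methyl-2-butene, CC=C(C)C
Why: Olefin cross-metathesis of a terminal alkene with excess 2-methyl-2-butene, the standard allyl-to-prenyl conversion; free phenols and aryl iodides are tolerated by the ruthenium carbene, and the trisubstituted product does not re-enter the cycle.

Step 6
Reactants: 8 vanillin (4-hydroxy-3-methoxybenzaldehyde)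
Product: 9 3-methoxy-4-(methoxymethoxy)benzaldehyde
Conditions: MOMCl, i-Pr2NEt, CH2Cl2, 0 °C → rt
Reagents that add atoms: chloromethyl methyl ether (MOMCl), COCCl
Why: MOM protection of the single phenol by O-alkylation; the aldehyde is untouched.

Step 7
Reactants: 9 3-methoxy-4-(methoxymethoxy)benzaldehyde
Product: 10 4-ethynyl-2-methoxy-1-(methoxymethoxy)benzene
Conditions: dimethyl (1-diazo-2-oxopropyl)phosphonate, K2CO3, MeOH, rt
Reagents that add atoms: dimethyl (1-diazo-2-oxopropyl)phosphonate, CC(=O)C(=[N+]=[N-])P(=O)(OC)OC
Why: Seyferth–Gilbert homologation in its Ohira–Bestmann form: methanolysis of the reagent gives the diazomethylphosphonate anion, which olefinates the aldehyde; loss of N2 and a 1,2-hydride shift give the terminal alkyne under conditions mild enough for the acetal.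

Step 8
Reactants: 7 2-iodo-3,5-bis(methoxymethoxy)-6-(3-methylbut-2-en-1-yl)phenol; 10 4-ethynyl-2-methoxy-1-(methoxymethoxy)benzene; 11 carbon monoxide
Product: 14 2-[3-methoxy-4-(methoxymethoxy)phenyl]-5,7-bis(methoxymethoxy)-8-(3-methylbut-2-en-1-yl)-4H-chromen-4-one, via ortho-hydroxyaryl ynone 12 (not isolated), via diethylamino enaminone 13 (not isolated)
Conditions: PdCl2(PPh3)2 (5 mol %), Et2NH, CO (20 atm), 120 °C
Reagents that add atoms: none
Why: Zerovalent palladium, formed from PdCl2(PPh3)2 under CO and amine, inserts into the carbon–iodine bond of 7; CO insertion gives the aroylpalladium iodide, and amine-assisted, copper-free transfer of the acetylide of 10 followed by reductive elimination gives ynone 12 (bonds C4a–C4 and C4–C3). Diethylamine then adds to 12 to give enaminone 13, whose phenoxide attacks C2 in a 6-endo-trig addition–elimination that expels the amine and closes ring C through O1–C2 as flavone 14. The closest known reaction type is the palladium-catalysed carbonylative coupling–cyclisation of ortho-iodophenols with terminal arylacetylenes under CO in a secondary amine, which gives flavones. No stereocentre is formed, since C2 stays trigonal. CO insertion must precede alkynyl transfer, because direct coupling would lead on to a 2-arylbenzofuran; CO pressure, the absence of copper and the two ortho substituents beside the carbon–palladium bond should secure this. The acylpalladium must take the alkyne and not the amine; the di-ortho-substituted aroyl group is shielded from direct amine attack, whereas the acetylide is delivered from the metal. Closure must be six-membered and not 5-exo-dig to the aurone; passage through 13 turns the choice into an addition–elimination at C2, and the ring fusion is fixed by the substrate, because the only free hydroxyl of 7 lies between the iodide and the prenyl group. The MOM acetals and the trisubstituted alkene are inert to amine, CO and zerovalent palladium.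

Step 9
Reactants: 14 2-[3-methoxy-4-(methoxymethoxy)phenyl]-5,7-bis(methoxymethoxy)-8-(3-methylbut-2-en-1-yl)-4H-chromen-4-one
Product: 16 (2S)-2-[3-methoxy-4-(methoxymethoxy)phenyl]-5,7-bis(methoxymethoxy)-8-(3-methylbut-2-en-1-yl)-2,3-dihydro-4H-chromen-4-one, via silyl enol ether 15 (not isolated)
Conditions: Cu(OAc)2·H2O (5 mol %), (S)-DTBM-SEGPHOS (5.5 mol %), (EtO)2MeSiH (3 equiv), toluene, 0 °C → rt; then 1 M aq. HCl, THF, 0 °C
Reagents that add atoms: none
Why: Asymmetric conjugate reduction by a bisphosphine-ligated hydride of monovalent copper, the reaction type known for chromones and beta-aryl cyclic enones. The chiral CuH complex delivers hydride to the Re face of C2, which gives (2S), and the copper enolate is silylated to 15; this shields the ketone from 1,2-reduction and the enolate from beta-elimination of the aryloxide until cold dilute acid releases 16. The isolated trisubstituted alkene and the acetals are not touched.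

Step 10
Reactants: 16 (2S)-2-[3-methoxy-4-(methoxymethoxy)phenyl]-5,7-bis(methoxymethoxy)-8-(3-methylbut-2-en-1-yl)-2,3-dihydro-4H-chromen-4-one
Product: 17 (2S)-5,7-dihydroxy-2-(4-hydroxy-3-methoxyphenyl)-8-(3-methylbut-2-en-1-yl)-2,3-dihydro-4H-chromen-4-one
Conditions: 3 M aq. HCl, MeOH, 50 °C
Reagents that add atoms: none
Why: Acid-catalysed acetal methanolysis (MOM cleavage), each methoxymethyl group leaving as dimethoxymethane; dilute acid at moderate temperature is the usual way to unmask prenylated flavanones. Forming a tertiary cation from the prenyl group or opening ring C needs stronger acid or longer heating, so C2 should keep its configuration.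

## Compound list

1 | phloroglucinol (benzene-1,3,5-triol) | Oc1cc(O)cc(O)c1 | starting material
2 | 3,5-bis(methoxymethoxy)phenol | COCOc1cc(O)cc(OCOC)c1 | intermediate
3 | 1-(allyloxy)-3,5-bis(methoxymethoxy)benzene | C=CCOc1cc(OCOC)cc(OCOC)c1 | intermediate
4 | (±)-6-allyl-3,5-bis(methoxymethoxy)cyclohexa-2,4-dien-1-one, the ortho-dienone of step 3 (not isolated) | C=CCC1C(=O)C=C(OCOC)C=C1OCOC | intermediate
5 | 2-allyl-3,5-bis(methoxymethoxy)phenol | C=CCc1c(O)cc(OCOC)cc1OCOC | intermediate
6 | 2-allyl-6-iodo-3,5-bis(methoxymethoxy)phenol | C=CCc1c(O)c(I)c(OCOC)cc1OCOC | intermediate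
7 | 2-iodo-3,5-bis(methoxymethoxy)-6-(3-methylbut-2-en-1-yl)phenol | CC(C)=CCc1c(O)c(I)c(OCOC)cc1OCOC | intermediate
8 | vanillin (4-hydroxy-3-methoxybenzaldehyde) | COc1cc(C=O)ccc1O | starting material
9 | 3-methoxy-4-(methoxymethoxy)benzaldehyde | COCOc1ccc(C=O)cc1OC | intermediate
10 | 4-ethynyl-2-methoxy-1-(methoxymethoxy)benzene | C#Cc1ccc(OCOC)c(OC)c1 | intermediate
11 | carbon monoxide | [C-]#[O+] | starting material
12 | 1-[2-hydroxy-4,6-bis(methoxymethoxy)-3-(3-methylbut-2-en-1-yl)phenyl]-3-[3-methoxy-4-(methoxymethoxy)phenyl]prop-2-yn-1-one, the ortho-hydroxyaryl ynone of step 8 (not isolated) | COCOc1ccc(C#CC(=O)c2c(O)c(CC=C(C)C)c(OCOC)cc2OCOC)cc1OC | intermediate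
13 | (E)-3-(diethylamino)-1-[2-hydroxy-4,6-bis(methoxymethoxy)-3-(3-methylbut-2-en-1-yl)phenyl]-3-[3-methoxy-4-(methoxymethoxy)phenyl]prop-2-en-1-one, the diethylamino enaminone of step 8 (not isolated; drawn as the E isomer, the geometry being lost when C2 becomes tetrahedral) | CCN(CC)/C(=C/C(=O)c1c(O)c(CC=C(C)C)c(OCOC)cc1OCOC)c1ccc(OCOC)c(OC)c1 | intermediate
14 | 2-[3-methoxy-4-(methoxymethoxy)phenyl]-5,7-bis(methoxymethoxy)-8-(3-methylbut-2-en-1-yl)-4H-chromen-4-one | COc1cc(-c2cc(=O)c3c(OCOC)cc(OCOC)c(CC=C(C)C)c3o2)ccc1OCOC | intermediate
15 | (2S)-4-{[diethoxy(methyl)silyl]oxy}-2-[3-methoxy-4-(methoxymethoxy)phenyl]-5,7-bis(methoxymethoxy)-8-(3-methylbut-2-en-1-yl)-2H-chromene, the silyl enol ether of step 9 (not isolated) | COc1cc([C@@H]2C=C(O[Si](C)(OCC)OCC)c3c(OCOC)cc(OCOC)c(CC=C(C)C)c3O2)ccc1OCOC | intermediate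
16 | (2S)-2-[3-methoxy-4-(methoxymethoxy)phenyl]-5,7-bis(methoxymethoxy)-8-(3-methylbut-2-en-1-yl)-2,3-dihydro-4H-chromen-4-one | COc1cc([C@@H]2CC(=O)c3c(OCOC)cc(OCOC)c(CC=C(C)C)c3O2)ccc1OCOC | intermediate
17 | (2S)-5,7-dihydroxy-2-(4-hydroxy-3-methoxyphenyl)-8-(3-methylbut-2-en-1-yl)-2,3-dihydro-4H-chromen-4-one | COc1cc([C@@H]2CC(=O)c3c(O)cc(O)c(CC=C(C)C)c3O2)ccc1O | target

## Step count and points of risk

Total step count: 10. Longest linear sequence: 8 steps (steps 1–5 and 8–10, from 1); the alkyne branch (steps 6 and 7) joins at step 8.

**Step 8 (key step).** The acylpalladium intermediate may be captured by the amine (amide formation), or alkynyl transfer may overtake CO insertion and lead on to five-membered closure. Oxidative addition into a very electron-rich, phenoxide-bearing carbon–iodine bond may also be slow enough for protodeiodination to compete.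

Fallback, without CO and without palladium, from 7 and 10, rejoining the route at 12:
- Phenol 7 is silylated (TBSOTf, 2,6-lutidine) to tert-butyl{2-iodo-3,5-bis(methoxymethoxy)-6-(3-methylbut-2-en-1-yl)phenoxy}dimethylsilane F1.
- Alkyne 10 is deprotonated (n-BuLi, THF, −78 °C) and acylated with N-methoxy-N-methylcarbamoyl chloride to the Weinreb amide N-methoxy-3-[3-methoxy-4-(methoxymethoxy)phenyl]-N-methylprop-2-ynamide F2.
- Iodine–magnesium exchange on F1 (i-PrMgCl·LiCl, THF) and addition of the arylmagnesium to F2 give the silyl-protected ynone 1-[2-(tert-butyldimethylsilyloxy)-4,6-bis(methoxymethoxy)-3-(3-methylbut-2-en-1-yl)phenyl]-3-[3-methoxy-4-(methoxymethoxy)phenyl]prop-2-yn-1-one F3.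
- Buffered Bu4NF (AcOH, THF) releases ynone 12. Et2NH in EtOH then takes it through 13 to 14 as in step 8.

**Step 9.** Hydride addition to a doubly donor-substituted vinylogous ester may be sluggish, and facial selectivity at C2 may be insufficient or of the opposite sense. Over-reduction at C4 or ring opening of the copper enolate by beta-elimination may also intervene.

Fallback, from 14, rejoining at 16:
- Non-asymmetric 1,4-reduction (LiBH(s-Bu)3, THF, −78 °C, AcOH quench) gives racemic 2-[3-methoxy-4-(methoxymethoxy)phenyl]-5,7-bis(methoxymethoxy)-8-(3-methylbut-2-en-1-yl)-2,3-dihydro-4H-chromen-4-one F4.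
- Kinetic resolution by asymmetric transfer hydrogenation (RuCl(p-cymene)[(R,R)-TsDPEN], HCO2H–Et3N) follows. By the usual facial preference of this catalyst for aryl ketones and hydride delivery anti to the C2 aryl group, the (2R)-ketone should be reduced to (2R,4R)-2-[3-methoxy-4-(methoxymethoxy)phenyl]-5,7-bis(methoxymethoxy)-8-(3-methylbut-2-en-1-yl)chroman-4-ol F5.
- The unreacted (S)-ketone 16 is separated from F5. The price is at most half of the material.

**Step 4.** Iodination may occur at the position para to the hydroxyl between the two MOM ethers, a second iodine may enter, or the iodonium source may attack the allyl alkene with ring closure by the phenol.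

Fallback by reversal of the order of events, from 2, rejoining at 6:
- Phenol 2, which has no alkene, is iodinated with the same buffered reagent to 2-iodo-3,5-bis(methoxymethoxy)phenol F6. Here substitution para to the hydroxyl would be revealed by the symmetry of the product.
- O-Allylation (allyl bromide, K2CO3, acetone) gives 1-(allyloxy)-2-iodo-3,5-bis(methoxymethoxy)benzene F7.
- Claisen rearrangement (PhNEt2, about 180 °C) proceeds through 6-allyl-2-iodo-3,5-bis(methoxymethoxy)cyclohexa-2,4-dien-1-one F8 to 6. The only free ortho position is the required one, so the regiochemistry is enforced; the cost is that an aryl iodide must survive the heating.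

**Step 10.** Prolonged acid may add the 7-hydroxyl across the prenyl alkene, or may open and reclose ring C with partial loss of configuration.

Fallback that moves the acid step in front of the stereocentre, from 14, rejoining at 17:
- The MOM groups are cleaved on the achiral flavone (3 M aq. HCl, MeOH, 50 °C) to 5,7-dihydroxy-2-(4-hydroxy-3-methoxyphenyl)-8-(3-methylbut-2-en-1-yl)-4H-chromen-4-one F9, where only the alkene is at stake.
- Silylation (TBSOTf, 2,6-lutidine, CH2Cl2) gives 5,7-bis(tert-butyldimethylsilyloxy)-2-[4-(tert-butyldimethylsilyloxy)-3-methoxyphenyl]-8-(3-methylbut-2-en-1-yl)-4H-chromen-4-one F10.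
- Copper hydride reduction as in step 9 gives (2S)-5,7-bis(tert-butyldimethylsilyloxy)-2-[4-(tert-butyldimethylsilyloxy)-3-methoxyphenyl]-8-(3-methylbut-2-en-1-yl)-2,3-dihydro-4H-chromen-4-one F11, the same silyl ether as A5.
- Desilylation with Et3N·3HF in THF, a weakly acidic fluoride source, gives 17 without protic mineral acid or base.

## Further compounds

F1 | step 8 | tert-butyl{2-iodo-3,5-bis(methoxymethoxy)-6-(3-methylbut-2-en-1-yl)phenoxy}dimethylsilane | CC(C)=CCc1c(O[Si](C)(C)C(C)(C)C)c(I)c(OCOC)cc1OCOC
F2 | step 8 | N-methoxy-3-[3-methoxy-4-(methoxymethoxy)phenyl]-N-methylprop-2-ynamide | CON(C)C(=O)C#Cc1ccc(OCOC)c(OC)c1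
F3 | step 8 | 1-[2-(tert-butyldimethylsilyloxy)-4,6-bis(methoxymethoxy)-3-(3-methylbut-2-en-1-yl)phenyl]-3-[3-methoxy-4-(methoxymethoxy)phenyl]prop-2-yn-1-one | COCOc1ccc(C#CC(=O)c2c(O[Si](C)(C)C(C)(C)C)c(CC=C(C)C)c(OCOC)cc2OCOC)cc1OC
F4 | step 9 | racemic 2-[3-methoxy-4-(methoxymethoxy)phenyl]-5,7-bis(methoxymethoxy)-8-(3-methylbut-2-en-1-yl)-2,3-dihydro-4H-chromen-4-one | COc1cc(C2CC(=O)c3c(OCOC)cc(OCOC)c(CC=C(C)C)c3O2)ccc1OCOC
F5 | step 9 | (2R,4R)-2-[3-methoxy-4-(methoxymethoxy)phenyl]-5,7-bis(methoxymethoxy)-8-(3-methylbut-2-en-1-yl)chroman-4-ol | COc1cc([C@H]2C[C@@H](O)c3c(OCOC)cc(OCOC)c(CC=C(C)C)c3O2)ccc1OCOC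
F6 | step 4 | 2-iodo-3,5-bis(methoxymethoxy)phenol | COCOc1cc(O)c(I)c(OCOC)c1
F7 | step 4 | 1-(allyloxy)-2-iodo-3,5-bis(methoxymethoxy)benzene | C=CCOc1cc(OCOC)cc(OCOC)c1I
F8 | step 4 | (±)-6-allyl-2-iodo-3,5-bis(methoxymethoxy)cyclohexa-2,4-dien-1-one | C=CCC1C(=O)C(I)=C(OCOC)C=C1OCOC
F9 | step 10 | 5,7-dihydroxy-2-(4-hydroxy-3-methoxyphenyl)-8-(3-methylbut-2-en-1-yl)-4H-chromen-4-one | COc1cc(-c2cc(=O)c3c(O)cc(O)c(CC=C(C)C)c3o2)ccc1O
F10 | step 10 | 5,7-bis(tert-butyldimethylsilyloxy)-2-[4-(tert-butyldimethylsilyloxy)-3-methoxyphenyl]-8-(3-methylbut-2-en-1-yl)-4H-chromen-4-one | COc1cc(-c2cc(=O)c3c(O[Si](C)(C)C(C)(C)C)cc(O[Si](C)(C)C(C)(C)C)c(CC=C(C)C)c3o2)ccc1O[Si](C)(C)C(C)(C)C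
F11 | step 10 | (2S)-5,7-bis(tert-butyldimethylsilyloxy)-2-[4-(tert-butyldimethylsilyloxy)-3-methoxyphenyl]-8-(3-methylbut-2-en-1-yl)-2,3-dihydro-4H-chromen-4-one | COc1cc([C@@H]2CC(=O)c3c(O[Si](C)(C)C(C)(C)C)cc(O[Si](C)(C)C(C)(C)C)c(CC=C(C)C)c3O2)ccc1O[Si](C)(C)C(C)(C)C
A1 | alternative 1 | 1-methoxy-7-methyl-1,3-bis(trimethylsilyloxy)octa-1,3,6-triene (enol ether geometry not fixed) | COC(O[Si](C)(C)C)=CC(O[Si](C)(C)C)=CCC=C(C)C
A2 | alternative 1 | (2S)-2-[3-methoxy-4-(methoxymethoxy)phenyl]-5-(phenylsulfinyl)-2,3-dihydro-4H-pyran-4-one (either sulfur epimer) | COCOc1ccc([C@@H]2CC(=O)C(S(=O)c3ccccc3)=CO2)cc1OC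
A3 | alternative 1 | (2S)-5,7-dihydroxy-2-[3-methoxy-4-(methoxymethoxy)phenyl]-8-(3-methylbut-2-en-1-yl)-2,3-dihydro-4H-chromen-4-one | COc1cc([C@@H]2CC(=O)c3c(O)cc(O)c(CC=C(C)C)c3O2)ccc1OCOC
A4 | alternative 2 | 2-diazo-1-[4,6-bis(tert-butyldimethylsilyloxy)-2-{[4-(tert-butyldimethylsilyloxy)-3-methoxyphenyl]methoxy}-3-(3-methylbut-2-en-1-yl)phenyl]ethan-1-one | COc1cc(COc2c(CC=C(C)C)c(O[Si](C)(C)C(C)(C)C)cc(O[Si](C)(C)C(C)(C)C)c2C(=O)C=[N+]=[N-])ccc1O[Si](C)(C)C(C)(C)C
A5 | alternative 2 | (2S)-5,7-bis(tert-butyldimethylsilyloxy)-2-[4-(tert-butyldimethylsilyloxy)-3-methoxyphenyl]-8-(3-methylbut-2-en-1-yl)-2,3-dihydro-4H-chromen-4-one | COc1cc([C@@H]2CC(=O)c3c(O[Si](C)(C)C(C)(C)C)cc(O[Si](C)(C)C(C)(C)C)c(CC=C(C)C)c3O2)ccc1O[Si](C)(C)C(C)(C)C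
A6 | alternative 3 | 2-hydroxy-4,6-bis(methoxymethoxy)-3-(3-methylbut-2-en-1-yl)benzaldehyde | O=Cc1c(O)c(CC=C(C)C)c(OCOC)cc1OCOC
A7 | alternative 3 | 4-ethenyl-2-methoxy-1-(methoxymethoxy)benzene | C=Cc1ccc(OCOC)c(OC)c1
A8 | alternative 3 | (2S,4S)-4-methoxy-2-[3-methoxy-4-(methoxymethoxy)phenyl]-5,7-bis(methoxymethoxy)-8-(3-methylbut-2-en-1-yl)chroman (2,4-cis) | COc1cc([C@@H]2C[C@H](OC)c3c(OCOC)cc(OCOC)c(CC=C(C)C)c3O2)ccc1OCOC
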